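The 7-oxabicyclo[2.2.1]heptane core carries its ether bond O7–C4 and the C3 side-chain bond on adjacent carbons, with C4 lying 1,4 to the oxygen-bearing C1. Both bonds are therefore cut across a former C3=C4 alkene of a cyclohex-3-en-1-ol. One photoredox operation oxidises that alkene, lets the C1 hydroxyl close the oxolane ring onto C4 and sends the resulting tertiary C3 radical into methyl acrylate from the exo face, creating the bicycle, the C3 quaternary centre and the C4 centre together. The precursor is an enantiopure 1,3-dimethylcyclohex-3-en-1-ol with a silyloxymethyl arm at C2, anti to the hydroxyl, made by desymmetrising a Birch-derived diene.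

Key step: step 6

Remark: ring atoms keep the locants C1 (methyl-bearing bridgehead), C2, C3, C4 (bridgehead CH), C5, C6, O7 in every name; the C2 arm is carried as a TIPS ether because an ester there would be cleaved by the hydride that opens the epoxide, the vicinal bromide/chloride is made last because it would not survive zinc or organometallic reagents, and the antipodes of the epoxidation ketone and of the bromochlorination ligand are assigned from their transition-state models and would be confirmed on 5 and 22.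

Step 1
Reactants: 1 2,6-dimethylbenzoic acid
Product: 2 2,6-dimethylcyclohexa-2,5-diene-1-carboxylic acid
Conditions: Li, NH3(l)/THF, −78 °C; NH4Cl; aq. HCl
Reagents that add atoms: none
Why: Birch reduction of a benzoic acid adds the two hydrogens at C1 and C4, leaving both methyl groups on the two alkenes of a mirror-symmetric 1,4-diene (no stereocentre).

Step 2
Reactants: 2 2,6-dimethylcyclohexa-2,5-diene-1-carboxylic acid
Product: 3 (2,6-dimethylcyclohexa-2,5-dien-1-yl)methanol
Conditions: LiAlH4, THF, 0 °C to rt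
Reagents that add atoms: none
Why: LiAlH4 reduction of the carboxylic acid to the primary alcohol; the unconjugated ring alkenes are inert to hydride.

Step 3
Reactants: 3 (2,6-dimethylcyclohexa-2,5-dien-1-yl)methanol
Product: 4 [(2,6-dimethylcyclohexa-2,5-dien-1-yl)methoxy]tri(propan-2-yl)silane
Conditions: TIPSCl, imidazole, DMF, rt
Reagents that add atoms: chlorotri(propan-2-yl)silane, CC(C)[Si](Cl)(C(C)C)C(C)C
Why: Silylation of the primary alcohol gives a hydride-stable, non-oxidisable group whose bulk blocks one ring face now and the endo face in the key step.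

Step 4
Reactants: 4 [(2,6-dimethylcyclohexa-2,5-dien-1-yl)methoxy]tri(propan-2-yl)silane
Product: 5 {[(1R,2R,6S)-1,3-dimethyl-7-oxabicyclo[4.1.0]hept-3-en-2-yl]methoxy}tri(propan-2-yl)silane (epoxide anti to the arm)
Conditions: Shi ketone of the L series (enantiomer of the D-fructose-derived catalyst, 30 mol%), KHSO5 (Oxone, 1.1 equiv), K2CO3, Bu4NHSO4, MeCN/CH2(OMe)2/aq. Na2B4O7 buffer, pH 10.5, −10 to 0 °C
Reagents that add atoms: potassium peroxymonosulfate, [K+].[O-]S(=O)(=O)OO
Why: Shi asymmetric epoxidation run as a desymmetrisation: the dioxirane must approach anti to the CH2OTIPS arm, and only on one of the two enantiotopic trisubstituted alkenes is that face also the one favoured by the spiro transition state (sense taken by analogy with 1-substituted cyclohexenes), which sets both epoxide carbons and makes C2 stereogenic.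

Step 5
Reactants: 5 {[(1R,2R,6S)-1,3-dimethyl-7-oxabicyclo[4.1.0]hept-3-en-2-yl]methoxy}tri(propan-2-yl)silane
Product: 6 (1S,2R)-1,3-dimethyl-2-{[tri(propan-2-yl)silyl]oxymethyl}cyclohex-3-en-1-ol (hydroxyl anti to the arm)
Conditions: LiAlH4, THF, 0 to 40 °C
Reagents that add atoms: none
Why: SN2 hydride opening of the trisubstituted epoxide at its less substituted carbon leaves the tertiary C–O bond untouched, so the C1 configuration and the anti relation to the arm are carried over.

Step 6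
Reactants: 6 (1S,2R)-1,3-dimethyl-2-{[tri(propan-2-yl)silyl]oxymethyl}cyclohex-3-en-1-ol; 7 methyl acrylate
Product: 8 methyl 3-[(1S,2R,3S,4R)-1,3-dimethyl-2-{[tri(propan-2-yl)silyl]oxymethyl}-7-oxabicyclo[2.2.1]heptan-3-yl]propanoate (C2 arm endo, C3 methyl endo, C3 chain exo)
Conditions: 9-mesityl-3,6-di-tert-butyl-10-phenylacridinium tetrafluoroborate (5 mol%), 7 (5 equiv), 2,6-lutidine (20 mol%), ClCH2CH2Cl (0.05 M), 450 nm LEDs, N2, rt
Reagents that add atoms: none
Why: Proposed new method: the excited acridinium (excited-state reduction potential near +2 V against SCE) oxidises the trisubstituted C3=C4 alkene to its radical cation, the C1 hydroxyl adds through a boat to C4, proton loss leaves the tertiary C3 radical, this nucleophilic radical adds to methyl acrylate, and the α-ester radical is reduced by the acridine radical (which restores the catalyst) and protonated, so the step is redox-neutral and loses no atoms. The closest known chemistry is acridinium-photoredox anti-Markovnikov hydroetherification of alkenols and polar radical crossover cycloaddition, here ended by a Giese addition instead of hydrogen-atom transfer. The oxolane O7–C1–C6–C5–C4 closes 5-exo-trig along the C1–C6–C5–C4 tether (the same bond seen along C1–C2–C3–C4 is 5-endo), which creates the bicyclo[2.2.1] skeleton. C4 is fixed by the tether, since O7 can bridge C1 and C4 on one face only, and C3 is fixed by exo attack on the radical, because the endo face is screened by the C5–C6 bridge and by the endo CH2OTIPS arm, so the methyl ends endo. The step needs O–C4 rather than O–C3 bonding (C3 would give an oxetane and a less stable radical), exo C–C bond formation, and trapping of the C3 radical by acrylate before it is reduced or abstracts hydrogen; geometry secures the first, sterics the second, and excess acrylate without any thiol co-catalyst serves the third.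

Step 7
Reactants: 8 methyl 3-[(1S,2R,3S,4R)-1,3-dimethyl-2-{[tri(propan-2-yl)silyl]oxymethyl}-7-oxabicyclo[2.2.1]heptan-3-yl]propanoate
Product: 9 3-[(1S,2R,3S,4R)-1,3-dimethyl-2-{[tri(propan-2-yl)silyl]oxymethyl}-7-oxabicyclo[2.2.1]heptan-3-yl]propanal
Conditions: i-Bu2AlH (1.1 equiv), CH2Cl2, −78 °C; aq. KNaC4H4O6
Reagents that add atoms: none
Why: Partial reduction of a methyl ester with i-Bu2AlH stops at the aldehyde because the tetrahedral aluminium hemiacetal persists at −78 °C; the silyl ether is inert.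

Step 8
Reactants: 9 3-[(1S,2R,3S,4R)-1,3-dimethyl-2-{[tri(propan-2-yl)silyl]oxymethyl}-7-oxabicyclo[2.2.1]heptan-3-yl]propanal
Product: 10 {[(1S,2R,3S,4R)-1,3-dimethyl-3-(4-methylpent-3-en-1-yl)-7-oxabicyclo[2.2.1]heptan-2-yl]methoxy}tri(propan-2-yl)silane
Conditions: i-PrPPh3I, n-BuLi, THF, 0 °C; then 9, −78 °C to rt
Reagents that add atoms: isopropyltriphenylphosphonium iodide, CC(C)[P+](c1ccccc1)(c1ccccc1)c1ccccc1.[I-]
Why: Wittig olefination of an unhindered aldehyde with the isopropylidene ylide gives the trisubstituted alkene, which has no geometric isomers.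

Step 9
Reactants: 10 {[(1S,2R,3S,4R)-1,3-dimethyl-3-(4-methylpent-3-en-1-yl)-7-oxabicyclo[2.2.1]heptan-2-yl]methoxy}tri(propan-2-yl)silane
Product: 11 [(1S,2R,3S,4R)-1,3-dimethyl-3-(4-methylpent-3-en-1-yl)-7-oxabicyclo[2.2.1]heptan-2-yl]methanol
Conditions: Bu4NF, THF, rt
Reagents that add atoms: none
Why: Fluoride cleavage of the silyl ether, driven by the Si–F bond; nothing else in the molecule responds to fluoride.

Step 10
Reactants: 11 [(1S,2R,3S,4R)-1,3-dimethyl-3-(4-methylpent-3-en-1-yl)-7-oxabicyclo[2.2.1]heptan-2-yl]methanol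
Product: 12 [(1S,2R,3S,4R)-1,3-dimethyl-3-(4-methylpent-3-en-1-yl)-7-oxabicyclo[2.2.1]heptan-2-yl]methyl trifluoromethanesulfonate
Conditions: Tf2O, pyridine, CH2Cl2, −78 to −20 °C; used at once
Reagents that add atoms: trifluoromethanesulfonic anhydride, FC(F)(F)S(=O)(=O)OS(=O)(=O)C(F)(F)F
Why: Sulfonylation of the primary alcohol; the triflate is chosen because the carbon sits on a ring CH flanked by two quaternary carbons and needs the best leaving group for the coming SN2 step.

Step 11
Reactants: 12 [(1S,2R,3S,4R)-1,3-dimethyl-3-(4-methylpent-3-en-1-yl)-7-oxabicyclo[2.2.1]heptan-2-yl]methyl trifluoromethanesulfonate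
Product: 14 (1S,2S,3S,4R)-2-(but-3-yn-1-yl)-1,3-dimethyl-3-(4-methylpent-3-en-1-yl)-7-oxabicyclo[2.2.1]heptane, via TMS-alkyne 13 (not isolated)
Conditions: 1-(trimethylsilyl)propyne, n-BuLi, THF, −78 °C; add 12, −78 to 0 °C; then MeOH, K2CO3, rt
Reagents that add atoms: 1-(trimethylsilyl)propyne, CC#C[Si](C)(C)C
Why: SN2 alkylation of lithiated 1-(trimethylsilyl)propyne, which reacts at its propargylic carbon, followed by methanolysis of the C–Si bond in the same flask; no stereocentre is involved.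

Step 12
Reactants: 14 (1S,2S,3S,4R)-2-(but-3-yn-1-yl)-1,3-dimethyl-3-(4-methylpent-3-en-1-yl)-7-oxabicyclo[2.2.1]heptane
Product: 17 (2E)-5-[(1S,2S,3S,4R)-1,3-dimethyl-3-(4-methylpent-3-en-1-yl)-7-oxabicyclo[2.2.1]heptan-2-yl]-3-methylpent-2-en-1-ol, via alkenyldimethylalane 15 (not isolated), via lithium alkenylaluminate 16 (not isolated)
Conditions: Me3Al (3 equiv), Cp2ZrCl2 (0.3 equiv), CH2Cl2, 0 °C to rt; then n-BuLi, THF, −78 °C; (CH2O)n, −78 °C to rt
Reagents that add atoms: trimethylaluminium, C[Al](C)C; formaldehyde (as paraformaldehyde), C=O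
Why: Negishi zirconium-catalysed carboalumination adds methyl and aluminium syn across the terminal alkyne with methyl on the internal carbon, and the aluminate is trapped by formaldehyde with retention, so only the (E)-trisubstituted allylic alcohol can form; the prenyl alkene does not react.

Step 13
Reactants: 17 (2E)-5-[(1S,2S,3S,4R)-1,3-dimethyl-3-(4-methylpent-3-en-1-yl)-7-oxabicyclo[2.2.1]heptan-2-yl]-3-methylpent-2-en-1-ol
Product: 18 [(2S,3S)-3-{2-[(1S,2S,3S,4R)-1,3-dimethyl-3-(4-methylpent-3-en-1-yl)-7-oxabicyclo[2.2.1]heptan-2-yl]ethyl}-3-methyloxiran-2-yl]methanol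
Conditions: Ti(OiPr)4 (10 mol%), L-(+)-diethyl tartrate (12 mol%), t-BuOOH, 4 Å molecular sieves, CH2Cl2, −20 °C
Reagents that add atoms: tert-butyl hydroperoxide, CC(C)(C)OO
Why: Sharpless asymmetric epoxidation; L-(+)-tartrate delivers oxygen to the face that gives the (2S,3S)-epoxy alcohol (the geraniol case), fixing the future carbinol carbon, while the prenyl alkene, which has no allylic hydroxyl, is left alone.

Step 14
Reactants: 18 [(2S,3S)-3-{2-[(1S,2S,3S,4R)-1,3-dimethyl-3-(4-methylpent-3-en-1-yl)-7-oxabicyclo[2.2.1]heptan-2-yl]ethyl}-3-methyloxiran-2-yl]methanol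
Product: 19 (2R,3S)-2-(iodomethyl)-3-methyl-3-{2-[(1S,2S,3S,4R)-1,3-dimethyl-3-(4-methylpent-3-en-1-yl)-7-oxabicyclo[2.2.1]heptan-2-yl]ethyl}oxirane
Conditions: I2, PPh3, imidazole, Et2O/MeCN, 0 °C
Reagents that add atoms: iodine, II
Why: Appel-type iodination of the primary alcohol through its alkoxyphosphonium salt; both epoxide carbons keep their geometry (the C2 label changes only because CH2I outranks the ring carbon).

Step 15
Reactants: 19 (2R,3S)-2-(iodomethyl)-3-methyl-3-{2-[(1S,2S,3S,4R)-1,3-dimethyl-3-(4-methylpent-3-en-1-yl)-7-oxabicyclo[2.2.1]heptan-2-yl]ethyl}oxirane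
Product: 20 (3S)-5-[(1S,2S,3S,4R)-1,3-dimethyl-3-(4-methylpent-3-en-1-yl)-7-oxabicyclo[2.2.1]heptan-2-yl]-3-methylpent-1-en-3-ol
Conditions: Zn dust, AcOH (2 equiv), EtOH, 0 °C to rt
Reagents that add atoms: none
Why: Reductive ring-opening of a 2,3-epoxy iodide: zinc inserts into the C–I bond and β-elimination opens the epoxide, leaving the oxygen on the quaternary carbon with its configuration retained, which gives the (S)-vinyl carbinol.

Step 16
Reactants: 20 (3S)-5-[(1S,2S,3S,4R)-1,3-dimethyl-3-(4-methylpent-3-en-1-yl)-7-oxabicyclo[2.2.1]heptan-2-yl]-3-methylpent-1-en-3-ol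
Product: 21 (2E)-5-[(1S,2S,3S,4R)-2-[(3S)-3-hydroxy-3-methylpent-4-en-1-yl]-1,3-dimethyl-7-oxabicyclo[2.2.1]heptan-3-yl]-2-methylpent-2-en-1-ol
Conditions: SeO2 (0.3 equiv), t-BuOOH (3 equiv), salicylic acid (0.1 equiv), CH2Cl2, rt
Reagents that add atoms: tert-butyl hydroperoxide, CC(C)(C)OO
Why: Selenium dioxide allylic oxidation (ene reaction, then [2,3]-sigmatropic shift) hydroxylates the (E)-methyl at the more substituted end of the trisubstituted alkene, as it does for linalool itself; the vinyl carbinol has no allylic hydrogen and is spared.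

Step 17
Reactants: 21 (2E)-5-[(1S,2S,3S,4R)-2-[(3S)-3-hydroxy-3-methylpent-4-en-1-yl]-1,3-dimethyl-7-oxabicyclo[2.2.1]heptan-3-yl]-2-methylpent-2-en-1-ol
Product: 22 (2R,3S)-3-bromo-2-chloro-5-[(1S,2S,3S,4R)-2-[(3S)-3-hydroxy-3-methylpent-4-en-1-yl]-1,3-dimethyl-7-oxabicyclo[2.2.1]heptan-3-yl]-2-methylpentan-1-ol
Conditions: NBS (1.05 equiv), ClTi(OiPr)3 (1.1 equiv), chiral tridentate Schiff-base diol ligand (salicylaldimine of a tert-leucine-derived 1,1-diaryl amino alcohol, 30 mol%, the antipode that brominates the Si face of the alkene CH), hexanes, −20 °C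
Reagents that add atoms: N-bromosuccinimide, BrN1C(=O)CCC1=O; chlorotitanium triisopropoxide, CC(C)O[Ti](Cl)(OC(C)C)OC(C)C
Why: Titanium-mediated catalytic enantioselective bromochlorination of an allylic alcohol: the primary alkoxide binds titanium, the ligand dictates the face of bromonium formation and chloride is delivered anti to the adjacent tertiary carbon (Markovnikov sense), which sets the (S)-C–Br centre, while the electron-poor vinyl group is far less nucleophilic.

Step 18
Reactants: 22 (2R,3S)-3-bromo-2-chloro-5-[(1S,2S,3S,4R)-2-[(3S)-3-hydroxy-3-methylpent-4-en-1-yl]-1,3-dimethyl-7-oxabicyclo[2.2.1]heptan-3-yl]-2-methylpentan-1-ol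
Product: 23 (2R,3S)-3-bromo-2-chloro-5-[(1S,2S,3S,4R)-2-[(3S)-3-hydroxy-3-methylpent-4-en-1-yl]-1,3-dimethyl-7-oxabicyclo[2.2.1]heptan-3-yl]-2-methylpentyl trifluoromethanesulfonate
Conditions: Tf2O (1.05 equiv), pyridine, CH2Cl2, −78 °C; used cold and at once
Reagents that add atoms: trifluoromethanesulfonic anhydride, FC(F)(F)S(=O)(=O)OS(=O)(=O)C(F)(F)F
Why: Selective sulfonylation: at −78 °C with one equivalent only the primary hydroxyl reacts, the hindered tertiary allylic alcohol does not.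

Step 19
Reactants: 23 (2R,3S)-3-bromo-2-chloro-5-[(1S,2S,3S,4R)-2-[(3S)-3-hydroxy-3-methylpent-4-en-1-yl]-1,3-dimethyl-7-oxabicyclo[2.2.1]heptan-3-yl]-2-methylpentyl trifluoromethanesulfonate
Product: 24 (3S)-5-[(1S,2S,3S,4R)-3-[(3S)-3-bromo-4-chloro-4-methylpentyl]-1,3-dimethyl-7-oxabicyclo[2.2.1]heptan-2-yl]-3-methylpent-1-en-3-ol (CNP0297543.1)
Conditions: LiEt3BH (3 equiv, the first deprotonates the tertiary alcohol), THF, −78 to 0 °C
Reagents that add atoms: none
Why: SN2 hydride displacement of the primary triflate (deoxygenation to methyl); the secondary bromide and tertiary chloride, each next to a fully substituted carbon, are much slower electrophiles than a triflate in the cold, and the chlorine-bearing carbon becomes the non-stereogenic CMe2Cl group.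

Compound list
1 | 2,6-dimethylbenzoic acid | Cc1cccc(C)c1C(=O)O | starting material
2 | 2,6-dimethylcyclohexa-2,5-diene-1-carboxylic acid | CC1=CCC=C(C)C1C(=O)O | intermediate
3 | (2,6-dimethylcyclohexa-2,5-dien-1-yl)methanol | CC1=CCC=C(C)C1CO | intermediate
4 | [(2,6-dimethylcyclohexa-2,5-dien-1-yl)methoxy]tri(propan-2-yl)silane | CC1=CCC=C(C)C1CO[Si](C(C)C)(C(C)C)C(C)C | intermediate
5 | {[(1R,2R,6S)-1,3-dimethyl-7-oxabicyclo[4.1.0]hept-3-en-2-yl]methoxy}tri(propan-2-yl)silane | CC(C)[Si](OC[C@H]1C(C)=CC[C@@H]2O[C@]12C)(C(C)C)C(C)C | intermediate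
6 | (1S,2R)-1,3-dimethyl-2-{[tri(propan-2-yl)silyl]oxymethyl}cyclohex-3-en-1-ol | CC(C)[Si](OC[C@H]1C(C)=CCC[C@]1(C)O)(C(C)C)C(C)C | intermediate
7 | methyl acrylate | C=CC(=O)OC | starting material
8 | methyl 3-[(1S,2R,3S,4R)-1,3-dimethyl-2-{[tri(propan-2-yl)silyl]oxymethyl}-7-oxabicyclo[2.2.1]heptan-3-yl]propanoate | CC(C)[Si](OC[C@H]1[C@](C)(CCC(=O)OC)[C@H]2CC[C@]1(C)O2)(C(C)C)C(C)C | intermediate
9 | 3-[(1S,2R,3S,4R)-1,3-dimethyl-2-{[tri(propan-2-yl)silyl]oxymethyl}-7-oxabicyclo[2.2.1]heptan-3-yl]propanal | CC(C)[Si](OC[C@H]1[C@](C)(CCC=O)[C@H]2CC[C@]1(C)O2)(C(C)C)C(C)C | intermediate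
10 | {[(1S,2R,3S,4R)-1,3-dimethyl-3-(4-methylpent-3-en-1-yl)-7-oxabicyclo[2.2.1]heptan-2-yl]methoxy}tri(propan-2-yl)silane | CC(C)[Si](OC[C@H]1[C@](C)(CCC=C(C)C)[C@H]2CC[C@]1(C)O2)(C(C)C)C(C)C | intermediate
11 | [(1S,2R,3S,4R)-1,3-dimethyl-3-(4-methylpent-3-en-1-yl)-7-oxabicyclo[2.2.1]heptan-2-yl]methanol | OC[C@H]1[C@](C)(CCC=C(C)C)[C@H]2CC[C@]1(C)O2 | intermediate
12 | [(1S,2R,3S,4R)-1,3-dimethyl-3-(4-methylpent-3-en-1-yl)-7-oxabicyclo[2.2.1]heptan-2-yl]methyl trifluoromethanesulfonate | O=S(=O)(OC[C@H]1[C@](C)(CCC=C(C)C)[C@H]2CC[C@]1(C)O2)C(F)(F)F | intermediate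
13 | trimethyl{4-[(1S,2S,3S,4R)-1,3-dimethyl-3-(4-methylpent-3-en-1-yl)-7-oxabicyclo[2.2.1]heptan-2-yl]but-1-yn-1-yl}silane | C[Si](C)(C)C#CCC[C@H]1[C@](C)(CCC=C(C)C)[C@H]2CC[C@]1(C)O2 | intermediate (not isolated)
14 | (1S,2S,3S,4R)-2-(but-3-yn-1-yl)-1,3-dimethyl-3-(4-methylpent-3-en-1-yl)-7-oxabicyclo[2.2.1]heptane | C#CCC[C@H]1[C@](C)(CCC=C(C)C)[C@H]2CC[C@]1(C)O2 | intermediate
15 | dimethyl{(1E)-2-methyl-4-[(1S,2S,3S,4R)-1,3-dimethyl-3-(4-methylpent-3-en-1-yl)-7-oxabicyclo[2.2.1]heptan-2-yl]but-1-en-1-yl}alane (Al cis to the new methyl) | C[Al](C)/C=C(\C)CC[C@H]1[C@](C)(CCC=C(C)C)[C@H]2CC[C@]1(C)O2 | intermediate (not isolated)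
16 | lithium butyl(dimethyl){(1E)-2-methyl-4-[(1S,2S,3S,4R)-1,3-dimethyl-3-(4-methylpent-3-en-1-yl)-7-oxabicyclo[2.2.1]heptan-2-yl]but-1-en-1-yl}aluminate | [Li+].CCCC[Al-](C)(C)/C=C(\C)CC[C@H]1[C@](C)(CCC=C(C)C)[C@H]2CC[C@]1(C)O2 | intermediate (not isolated)
17 | (2E)-5-[(1S,2S,3S,4R)-1,3-dimethyl-3-(4-methylpent-3-en-1-yl)-7-oxabicyclo[2.2.1]heptan-2-yl]-3-methylpent-2-en-1-ol | C/C(CC[C@H]1[C@](C)(CCC=C(C)C)[C@H]2CC[C@]1(C)O2)=C\CO | intermediate
18 | [(2S,3S)-3-{2-[(1S,2S,3S,4R)-1,3-dimethyl-3-(4-methylpent-3-en-1-yl)-7-oxabicyclo[2.2.1]heptan-2-yl]ethyl}-3-methyloxiran-2-yl]methanol | OC[C@@H]3O[C@@]3(C)CC[C@H]1[C@](C)(CCC=C(C)C)[C@H]2CC[C@]1(C)O2 | intermediate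
19 | (2R,3S)-2-(iodomethyl)-3-methyl-3-{2-[(1S,2S,3S,4R)-1,3-dimethyl-3-(4-methylpent-3-en-1-yl)-7-oxabicyclo[2.2.1]heptan-2-yl]ethyl}oxirane | IC[C@@H]3O[C@@]3(C)CC[C@H]1[C@](C)(CCC=C(C)C)[C@H]2CC[C@]1(C)O2 | intermediate
20 | (3S)-5-[(1S,2S,3S,4R)-1,3-dimethyl-3-(4-methylpent-3-en-1-yl)-7-oxabicyclo[2.2.1]heptan-2-yl]-3-methylpent-1-en-3-ol | C=C[C@@](C)(O)CC[C@H]1[C@](C)(CCC=C(C)C)[C@H]2CC[C@]1(C)O2 | intermediate
21 | (2E)-5-[(1S,2S,3S,4R)-2-[(3S)-3-hydroxy-3-methylpent-4-en-1-yl]-1,3-dimethyl-7-oxabicyclo[2.2.1]heptan-3-yl]-2-methylpent-2-en-1-ol | C=C[C@@](C)(O)CC[C@H]1[C@](C)(CC/C=C(\C)CO)[C@H]2CC[C@]1(C)O2 | intermediate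
22 | (2R,3S)-3-bromo-2-chloro-5-[(1S,2S,3S,4R)-2-[(3S)-3-hydroxy-3-methylpent-4-en-1-yl]-1,3-dimethyl-7-oxabicyclo[2.2.1]heptan-3-yl]-2-methylpentan-1-ol | C=C[C@@](C)(O)CC[C@H]1[C@](C)(CC[C@H](Br)[C@](C)(Cl)CO)[C@H]2CC[C@]1(C)O2 | intermediate
23 | (2R,3S)-3-bromo-2-chloro-5-[(1S,2S,3S,4R)-2-[(3S)-3-hydroxy-3-methylpent-4-en-1-yl]-1,3-dimethyl-7-oxabicyclo[2.2.1]heptan-3-yl]-2-methylpentyl trifluoromethanesulfonate | C=C[C@@](C)(O)CC[C@H]1[C@](C)(CC[C@H](Br)[C@](C)(Cl)COS(=O)(=O)C(F)(F)F)[C@H]2CC[C@]1(C)O2 | intermediate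
24 | (3S)-5-[(1S,2S,3S,4R)-3-[(3S)-3-bromo-4-chloro-4-methylpentyl]-1,3-dimethyl-7-oxabicyclo[2.2.1]heptan-2-yl]-3-methylpent-1-en-3-ol | C=C[C@@](C)(O)CC[C@H]1[C@](C)(CC[C@H](Br)C(C)(C)Cl)[C@H]2CC[C@]1(C)O2 | target

Total step count: 19. Longest linear sequence: 19 steps (1 to 24; methyl acrylate 7 enters at step 6).

Steps most likely to fail

Step 6 (Proposed new method). The radical cation may lose an allylic proton before the hydroxyl reaches C4 through the boat. The C3 radical may be reduced or abstract hydrogen before it meets the acrylate, giving plain hydroetherification. The adduct radical may add to further acrylate because its reduction by the acridine radical is slow. The fallback forms the same two bonds in two known operations, setting out from 6. PhSeCl with pyridine in CH2Cl2 at −78 °C gives anti selenoetherification through the seleniranium ion on the face opposite the hydroxyl; this closes O7–C4 and puts selenium on C3, giving (1S,2R,3R,4R)-1,3-dimethyl-3-(phenylselanyl)-2-{[tri(propan-2-yl)silyl]oxymethyl}-7-oxabicyclo[2.2.1]heptane F1 (selenium endo). Slow addition of Bu3SnH with AIBN to F1 and excess methyl acrylate 7 in benzene at 80 °C then generates the same tertiary C3 radical for a Giese addition from the exo face, and the route is rejoined at 8.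

Step 17. The tertiary allylic alcohol may compete with the primary one for titanium, which would erode facial control or chemoselectivity, and the deoxygenation that follows (steps 18 and 19) may cause reductive loss of the two halogens. The fallback gives up reagent control, sets out from 20 and bypasses steps 16 to 19. Uncatalysed Markovnikov bromochlorination (NBS, Bu4NCl, CH2Cl2, −78 °C) goes through the bromonium ion of the trisubstituted alkene, which is far more nucleophilic than the vinyl group, with chloride opening at the tertiary carbon. Both C–Br epimers should form, namely 24 and (3S)-5-[(1S,2S,3S,4R)-3-[(3R)-3-bromo-4-chloro-4-methylpentyl]-1,3-dimethyl-7-oxabicyclo[2.2.1]heptan-2-yl]-3-methylpent-1-en-3-ol F2, and preparative HPLC would be needed to remove F2; the route is rejoined at 24.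

Step 4. The catalyst may discriminate poorly between the two enantiotopic alkenes, or both alkenes may be epoxidised. The fallback replaces catalytic desymmetrisation by a covalent resolving group and sets out from 3. Esterification with (S)-2-methoxy-2-phenylacetic acid (DCC, DMAP, CH2Cl2) gives (2,6-dimethylcyclohexa-2,5-dien-1-yl)methyl (2S)-2-methoxy-2-phenylacetate F3. One equivalent of mCPBA (NaHCO3, CH2Cl2, 0 °C) epoxidises anti to the arm and should give two diastereomers, [(1R,2R,6S)-1,3-dimethyl-7-oxabicyclo[4.1.0]hept-3-en-2-yl]methyl (2S)-2-methoxy-2-phenylacetate F4 and its ring-enantiomeric partner [(1S,2S,6R)-1,3-dimethyl-7-oxabicyclo[4.1.0]hept-3-en-2-yl]methyl (2S)-2-methoxy-2-phenylacetate F5, to be separated by chromatography or crystallisation. LiAlH4 on F4 opens the epoxide and cleaves the ester to give (1S,2R)-2-(hydroxymethyl)-1,3-dimethylcyclohex-3-en-1-ol F6. Selective silylation of the primary hydroxyl of F6 (TIPSCl, imidazole, DMF) rejoins the route at 6.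

Further compounds
F1 | step 6 | (1S,2R,3R,4R)-1,3-dimethyl-3-(phenylselanyl)-2-{[tri(propan-2-yl)silyl]oxymethyl}-7-oxabicyclo[2.2.1]heptane | CC(C)[Si](OC[C@H]1[C@@](C)([Se]c3ccccc3)[C@H]2CC[C@]1(C)O2)(C(C)C)C(C)C
F2 | step 17 | (3S)-5-[(1S,2S,3S,4R)-3-[(3R)-3-bromo-4-chloro-4-methylpentyl]-1,3-dimethyl-7-oxabicyclo[2.2.1]heptan-2-yl]-3-methylpent-1-en-3-ol | C=C[C@@](C)(O)CC[C@H]1[C@](C)(CC[C@@H](Br)C(C)(C)Cl)[C@H]2CC[C@]1(C)O2
F3 | step 4 | (2,6-dimethylcyclohexa-2,5-dien-1-yl)methyl (2S)-2-methoxy-2-phenylacetate | CO[C@@H](c1ccccc1)C(=O)OCC1C(C)=CCC=C1C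
F4 | step 4 | [(1R,2R,6S)-1,3-dimethyl-7-oxabicyclo[4.1.0]hept-3-en-2-yl]methyl (2S)-2-methoxy-2-phenylacetate | CO[C@@H](c1ccccc1)C(=O)OC[C@H]1C(C)=CC[C@@H]2O[C@]12C
F5 | step 4 | [(1S,2S,6R)-1,3-dimethyl-7-oxabicyclo[4.1.0]hept-3-en-2-yl]methyl (2S)-2-methoxy-2-phenylacetate | CO[C@@H](c1ccccc1)C(=O)OC[C@@H]1C(C)=CC[C@H]2O[C@@]12C
F6 | step 4 | (1S,2R)-2-(hydroxymethyl)-1,3-dimethylcyclohex-3-en-1-ol | OC[C@H]1C(C)=CCC[C@]1(C)O
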